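**Strategy.** The γ-butyrolactone ring (O1, C2–C5) with its C4 carboxyl group is the carbon skeleton of natural (2R,3S)-isocitric acid lactone, whose extra C5 carboxyl sits exactly where the side chain begins. Everything rests on cutting C5–C1′. A nickel-electrocatalytic doubly decarboxylative coupling joins the C5 redox-active ester of the lactone (C4 acid masked as tert-butyl ester) to the redox-active ester of 14-acetoxytetradecanoic acid. The step exploits ring oxygen O1, which stabilises the C5 radical, and the C4 substituent of the five-membered ring, which steers bond formation to the opposite face and so turns the cis chiral-pool lactone into the trans product. A temporary bicyclic anhydride differentiates the two carboxyl groups.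

Key step: step 6

Remark on locants: the text uses lactone locants O1, C2 (C=O), C3 (=CH2), C4 (CO2H), C5 (side chain) and C1′–C13′. The systematic names use oxolane locants, so C5 of the text is C2 of the names and C4 is C3.
Assumption: monopotassium (2R,3S)-isocitrate (the natural threo-Ds salt) and 14-hydroxytetradecanoic acid are taken as catalogue compounds.

Step 1
Reactants: 1 monopotassium (2R,3S)-isocitrate
Product: 2 (2R,3S)-5-oxooxolane-2,3-dicarboxylic acid (isocitric acid lactone, carboxyl groups cis)
Conditions: 2 M aq HCl, evaporate; 100 °C, vacuum; take up in acetone, filter, concentrate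
Reagents that add atoms: none
Why: Acid frees the triacid, and its γ-hydroxy acid unit closes to the five-membered lactone on heating (intramolecular Fischer-type esterification) without touching either stereocentre.

Step 2
Reactants: 2 (2R,3S)-5-oxooxolane-2,3-dicarboxylic acid
Product: 3 (3aS,6aR)-dihydrofuro[3,4-b]furan-2,4,6(3H)-trione (cis-fused lactone anhydride)
Conditions: Ac2O, 70 °C; evaporate with toluene
Reagents that add atoms: none
Why: Dehydrative anhydride exchange closes the five-membered anhydride, which only the cis-1,2-diacid can form, so the relative configuration is locked while the two carboxyl carbons become electronically different.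

Step 3
Reactants: 3 cis-fused lactone anhydride
Product: 5 3-tert-butyl 2-(1,3-dioxoisoindolin-2-yl) (2R,3S)-5-oxooxolane-2,3-dicarboxylate, via redox-active ester acid 4 (not isolated)
Conditions: N-hydroxyphthalimide (1.0 equiv), DMAP (cat.), THF, −20 to 0 °C; then Cl3CC(=NH)Ot-Bu, CH2Cl2/cyclohexane, rt
Reagents that add atoms: N-hydroxyphthalimide O=C1c2ccccc2C(=O)N1O; tert-butyl 2,2,2-trichloroacetimidate CC(C)(C)OC(=N)C(Cl)(Cl)Cl
Why: Nucleophilic acyl substitution should open the anhydride kinetically at the more electrophilic carbonyl next to the O-bearing carbon, as in α-acyloxysuccinic anhydrides, and the freed C4 acid is trapped at once by base-free imidate tert-butylation before it can close back onto the activated ester.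

Step 4
Reactants: 6 14-hydroxytetradecanoic acid
Product: 7 14-acetoxytetradecanoic acid
Conditions: Ac2O, pyridine, DMAP (cat.), CH2Cl2, rt; then H2O; 1 M HCl wash
Reagents that add atoms: acetic anhydride CC(=O)OC(C)=O
Why: Standard O-acetylation of the primary alcohol, in which any mixed anhydride formed at the acid terminus is hydrolysed in the aqueous quench.

Step 5
Reactants: 7 14-acetoxytetradecanoic acid
Product: 8 1,3-dioxoisoindolin-2-yl 14-acetoxytetradecanoate
Conditions: N-hydroxyphthalimide, DIC, DMAP (cat.), CH2Cl2, rt
Reagents that add atoms: N-hydroxyphthalimide O=C1c2ccccc2C(=O)N1O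
Why: Carbodiimide (Steglich-type) esterification gives the N-acyloxyphthalimide, and the acetate is inert under these conditions.

Step 6
Reactants: 5 3-tert-butyl 2-(1,3-dioxoisoindolin-2-yl) (2R,3S)-5-oxooxolane-2,3-dicarboxylate; 8 1,3-dioxoisoindolin-2-yl 14-acetoxytetradecanoate (3 equiv)
Product: 9 tert-butyl (2R,3S)-2-(13-acetoxytridecyl)-5-oxooxolane-3-carboxylate (trans)
Conditions: NiCl2·6H2O (20 mol %), 2,2′:6′,2″-terpyridine (20 mol %), NaI, DMF, undivided cell, Mg(+)/RVC(−), constant current, rt; aq HCl work-up
Reagents that add atoms: none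
Why: Cathodically generated low-valent Ni–terpyridine reduces both N-acyloxyphthalimides by single-electron transfer, each fragments with loss of CO2 and phthalimide anion to the O1-stabilised C5 lactone radical and the primary C1′ radical, both are captured at nickel, and C(sp3)–C(sp3) reductive elimination forms C5–C1′ while the magnesium anode supplies the electrons. The closest known reaction type is the Ni-electrocatalytic doubly decarboxylative cross-coupling of redox-active esters, established for secondary α-oxygenated partners with primary alkyl partners. No ring is closed. C5 is planarised in the radical, so the cis configuration of 5 is erased and the new bond should form on the ring face anti to the bulky C4 CO2t-Bu group, giving the trans (2R,3S) product, while C4 is untouched and carries the absolute configuration from the chiral pool. The step needs cross- over homo-coupling, secured by the different character of the two radicals (stabilised secondary versus primary) and the excess of the cheap partner 8. It also needs coupling over β-hydride elimination towards C4, which the tridentate ligand disfavours, and lactone, tert-butyl ester and acetate are inert at the mild potential.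

Step 7
Reactants: 9 tert-butyl (2R,3S)-2-(13-acetoxytridecyl)-5-oxooxolane-3-carboxylate
Product: 12 tert-butyl (2R,3S)-2-(13-acetoxytridecyl)-4-methylidene-5-oxooxolane-3-carboxylate, via Mannich base 10 (not isolated), via trimethylammonium iodide 11 (not isolated)
Conditions: LiHMDS (1.05 equiv), THF, −78 °C; Me2N=CH2+ I−, −78 °C to rt; then MeI, CH2Cl2, rt; then sat. aq NaHCO3/CH2Cl2, rt
Reagents that add atoms: Eschenmoser's salt C=[N+](C)C.[I-]; methyl iodide CI (stays only in intermediate 11)
Why: The lactone C3–H2 is more acidic and less hindered than the acetate CH3 or C4–H, so one equivalent of base at −78 °C should give the C3 enolate, and Mannich aminomethylation (anti to the C4 ester), N-methylation and Hofmann-type β-elimination under bicarbonate then install the exocyclic methylene, destroying the transient C3 stereocentre and leaving C4 and C5 alone.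

Step 8
Reactants: 12 tert-butyl (2R,3S)-2-(13-acetoxytridecyl)-4-methylidene-5-oxooxolane-3-carboxylate
Product: 13 (2R,3S)-2-(13-acetoxytridecyl)-4-methylidene-5-oxooxolane-3-carboxylic acid (target)
Conditions: TFA/CH2Cl2 (1:3), 0 °C to rt; evaporate
Reagents that add atoms: none
Why: Acidolysis of the tert-butyl ester (loss of the tert-butyl cation as isobutene) spares acetate, lactone and acrylate, and the acidic medium avoids base-induced C4 epimerisation or migration of the exocyclic alkene into the ring.

**Compound list**
1 | monopotassium (2R,3S)-isocitrate | OC(=O)C[C@H](C(=O)O)[C@@H](O)C(=O)[O-].[K+] | starting material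
2 | (2R,3S)-5-oxooxolane-2,3-dicarboxylic acid (isocitric acid lactone) | O=C1C[C@H](C(=O)O)[C@H](C(=O)O)O1 | intermediate
3 | (3aS,6aR)-dihydrofuro[3,4-b]furan-2,4,6(3H)-trione | O=C1C[C@@H]2C(=O)OC(=O)[C@@H]2O1 | intermediate
4 | (2R,3S)-2-{[(1,3-dioxoisoindolin-2-yl)oxy]carbonyl}-5-oxooxolane-3-carboxylic acid | O=C1C[C@H](C(=O)O)[C@H](C(=O)ON2C(=O)c3ccccc3C2=O)O1 | intermediate
5 | 3-tert-butyl 2-(1,3-dioxoisoindolin-2-yl) (2R,3S)-5-oxooxolane-2,3-dicarboxylate | O=C1C[C@H](C(=O)OC(C)(C)C)[C@H](C(=O)ON2C(=O)c3ccccc3C2=O)O1 | intermediate
6 | 14-hydroxytetradecanoic acid | OCCCCCCCCCCCCCC(=O)O | starting material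
7 | 14-acetoxytetradecanoic acid | CC(=O)OCCCCCCCCCCCCCC(=O)O | intermediate
8 | 1,3-dioxoisoindolin-2-yl 14-acetoxytetradecanoate | CC(=O)OCCCCCCCCCCCCCC(=O)ON1C(=O)c2ccccc2C1=O | intermediate
9 | tert-butyl (2R,3S)-2-(13-acetoxytridecyl)-5-oxooxolane-3-carboxylate | O=C1C[C@H](C(=O)OC(C)(C)C)[C@@H](CCCCCCCCCCCCCOC(C)=O)O1 | intermediate
10 | tert-butyl (2R,3S,4R)-2-(13-acetoxytridecyl)-4-[(dimethylamino)methyl]-5-oxooxolane-3-carboxylate | O=C1[C@@H](CN(C)C)[C@H](C(=O)OC(C)(C)C)[C@@H](CCCCCCCCCCCCCOC(C)=O)O1 | intermediate
11 | {(2R,3S,4R)-2-(13-acetoxytridecyl)-3-(tert-butoxycarbonyl)-5-oxooxolan-4-yl}methyl-trimethylammonium iodide | O=C1[C@@H](C[N+](C)(C)C)[C@H](C(=O)OC(C)(C)C)[C@@H](CCCCCCCCCCCCCOC(C)=O)O1.[I-] | intermediate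
12 | tert-butyl (2R,3S)-2-(13-acetoxytridecyl)-4-methylidene-5-oxooxolane-3-carboxylate | C=C1C(=O)O[C@H](CCCCCCCCCCCCCOC(C)=O)[C@H]1C(=O)OC(C)(C)C | intermediate
13 | (2R,3S)-2-(13-acetoxytridecyl)-4-methylidene-5-oxooxolane-3-carboxylic acid | C=C1C(=O)O[C@H](CCCCCCCCCCCCCOC(C)=O)[C@H]1C(=O)O | target

Total step count: 8. Longest linear sequence: 6 (steps 1, 2, 3, 6, 7, 8).

**Steps most likely to fail**

Step 6. The two radicals may homocouple statistically. The C5 nickel alkyl may also undergo β-hydride elimination or hydrogen capture, and facial selectivity at C5 may be eroded. The fallback replaces the coupling of two electrophiles by a nucleophile–electrophile coupling and sets out from 7 and 5.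
- Acid 7 is submitted to Hunsdiecker-type iododecarboxylation (PhI(OAc)2, I2, light) to give 13-iodotridecyl acetate F1.
- Direct zinc insertion (Zn dust, LiCl, THF), which tolerates the acetate, gives (13-acetoxytridecyl)zinc iodide F2.
- A nickel/bipyridine-catalysed decarboxylative Negishi-type alkyl–alkyl coupling of F2 with 5 (NiCl2·glyme, 4,4′-di-tert-butyl-2,2′-bipyridine, THF/DMF) comes back to the route at 9. The same anti-to-C4 control applies.

Step 3. Acyl transfer to N-hydroxyphthalimide is reversible. The free C4 acid may close back onto the activated ester and scramble the regiochemistry, or the nucleophile may attack the wrong carbonyl. The fallback uses an irreversible alcoholysis and an orthogonal ester pair and sets out from 3.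
- Allyl alcohol opens the anhydride at the same carbonyl to give (2R,3S)-2-(allyloxycarbonyl)-5-oxooxolane-3-carboxylic acid F3.
- The trichloroacetimidate converts F3 into 2-allyl 3-tert-butyl (2R,3S)-5-oxooxolane-2,3-dicarboxylate F4, which can be purified from any regioisomer.
- Tsuji–Trost deallylation (Pd(PPh3)4, morpholine) frees (2R,3S)-3-(tert-butoxycarbonyl)-5-oxooxolane-2-carboxylic acid F5.
- DIC/N-hydroxyphthalimide esterification of F5 comes back to the route at 5.

Step 7. Deprotonation of the acetate or of C4–H may compete, leading to acyl transfer, E1cB opening of the lactone or epimerisation. The exocyclic alkene may also migrate into the ring during the elimination. The fallback avoids amide bases through a decarboxylative methylenation and sets out from 9.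
- TFA gives (2R,3S)-2-(13-acetoxytridecyl)-5-oxooxolane-3-carboxylic acid F6.
- Methyl magnesium carbonate in DMF at 135 °C carboxylates C3 and is expected to strip the acetate. After acid work-up this gives (2R,3S)-2-(13-hydroxytridecyl)-5-oxooxolane-3,4-dicarboxylic acid F7, epimeric at the malonic carbon.
- Aqueous formaldehyde, N-methylaniline, NaOAc and AcOH effect Mannich condensation and decarboxylative elimination to (2R,3S)-2-(13-hydroxytridecyl)-4-methylidene-5-oxooxolane-3-carboxylic acid F8.
- Acetylation of the primary alcohol (Ac2O, Sc(OTf)3 cat., then water) comes back to the route at 13.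

**Further compounds**
F1 | step 6 | 13-iodotridecyl acetate | CC(=O)OCCCCCCCCCCCCCI
F2 | step 6 | (13-acetoxytridecyl)zinc iodide | CC(=O)OCCCCCCCCCCCCC[Zn]I
F3 | step 3 | (2R,3S)-2-(allyloxycarbonyl)-5-oxooxolane-3-carboxylic acid | O=C1C[C@H](C(=O)O)[C@H](C(=O)OCC=C)O1
F4 | step 3 | 2-allyl 3-tert-butyl (2R,3S)-5-oxooxolane-2,3-dicarboxylate | O=C1C[C@H](C(=O)OC(C)(C)C)[C@H](C(=O)OCC=C)O1
F5 | step 3 | (2R,3S)-3-(tert-butoxycarbonyl)-5-oxooxolane-2-carboxylic acid | O=C1C[C@H](C(=O)OC(C)(C)C)[C@H](C(=O)O)O1
F6 | step 7 | (2R,3S)-2-(13-acetoxytridecyl)-5-oxooxolane-3-carboxylic acid | O=C1C[C@H](C(=O)O)[C@@H](CCCCCCCCCCCCCOC(C)=O)O1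
F7 | step 7 | (2R,3S)-2-(13-hydroxytridecyl)-5-oxooxolane-3,4-dicarboxylic acid | O=C1C(C(=O)O)[C@H](C(=O)O)[C@@H](CCCCCCCCCCCCCO)O1
F8 | step 7 | (2R,3S)-2-(13-hydroxytridecyl)-4-methylidene-5-oxooxolane-3-carboxylic acid | C=C1C(=O)O[C@H](CCCCCCCCCCCCCO)[C@H]1C(=O)O
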